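**Retrosynthetic overview**

- Numbering used throughout: ring A is the cyclopentenone C1(=O)–C2(OMe)=C3(Ar)–C4–C5(OMe)(Ar), C6 is the exocyclic carbon on C4, and ring B is the oxirane C4–C6–O.
- The strategy rests on ring A being the sum of three components: C2–C3 (an aryl methoxyalkyne), C4–C5 with C6 attached (the donor-substituted π-bond of a 1-aryl-1-methoxyallene) and C1 (CO). One cobalt [2+2+1] step forms C3–C4, C5–C1 and C1–C2 and sets C5.
- Ring B follows from the C4=C6 methylene: anti bromohydrin (Br on C6, OH on C4 cis to the C5 aryl), base closure, then release of the two phenols.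
- Alkyne and allene both come from silyl-protected 4-iodophenol by Negishi coupling, with zinc methoxyacetylide and with 1-methoxyallenylzinc chloride.
- Order of ring formation: ring A (step 6), then ring B (step 8).

Key step: step 6

Assumption: one enantiomer of the bridging ligand is taken to favour the (5R) product; which one is not assigned in advance, and either can be made from the corresponding 1-phenylethylamine with no other change.

**Route**

Step 1
Reactants: 1 4-iodophenol
Product: 2 triisopropyl(4-iodophenoxy)silane
Conditions: TIPSCl, imidazole, DMF, rt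
Reagents that add atoms: triisopropylsilyl chloride, CC(C)[Si](Cl)(C(C)C)C(C)C
Why: Imidazole-promoted silylation of the phenol (silyl ether formation) masks the acidic OH for the organometallic steps and should survive amide bases, zinc reagents and cobalt carbonyls.

Step 2
Reactants: 3 methoxyallene (1.3 equiv); 2 triisopropyl(4-iodophenoxy)silane
Product: 6 1-methoxy-1-[4-(triisopropylsilyloxy)phenyl]propa-1,2-diene, via 1-lithio-1-methoxyallene 4 (not isolated), via (1-methoxyallenyl)zinc chloride 5 (not isolated)
Conditions: n-BuLi (1.2 equiv), THF, −40 °C; ZnCl2, −40 to 0 °C; then 2, Pd(PPh3)4 (5 mol %), rt; chromatography on Et3N-deactivated silica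
Reagents that add atoms: none
Why: α-Lithiation of methoxyallene, transmetalation to zinc and Negishi coupling with the aryl iodide at the oxygen-bearing carbon is an established way to 1-aryl-1-alkoxyallenes; no stereocentre is formed.

Step 3
Reactants: 7 chloroacetaldehyde dimethyl acetal (1.5 equiv); 2 triisopropyl(4-iodophenoxy)silane
Product: 10 1-(methoxyethynyl)-4-(triisopropylsilyloxy)benzene, via lithium methoxyacetylide 8 (not isolated), via (methoxyethynyl)zinc chloride 9 (not isolated)
Conditions: LiNEt2 (3 equiv per 7, from Et2NH and n-BuLi), THF, 0 °C; ZnCl2, 0 °C; then 2, Pd(PPh3)4 (5 mol %), rt; work-up at pH 8, basic alumina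
Reagents that add atoms: none
Why: The lithium amide acts three times (loss of methanol, loss of HCl, deprotonation) to give the metallated ynol ether, whose zinc derivative undergoes Negishi coupling with the aryl iodide; no stereocentre is formed.

Step 4
Reactants: 11 1-phenylethylamine
Product: 12 N,N-bis(diphenylphosphino)-1-phenylethylamine
Conditions: Ph2PCl (2.05 equiv), Et3N, CH2Cl2, 0 °C to rt, under argon
Reagents that add atoms: chlorodiphenylphosphine, ClP(c1ccccc1)c1ccccc1
Why: Double P–N bond formation by aminolysis of the chlorophosphine is the standard preparation of bis(phosphino)amines; the stereocentre of the amine is not touched.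

Step 5
Reactants: 10 1-(methoxyethynyl)-4-(triisopropylsilyloxy)benzene; 12 N,N-bis(diphenylphosphino)-1-phenylethylamine
Product: 14 Co2(CO)4(μ-12)(μ-10) complex, via Co2(CO)6 alkyne complex 13 (not isolated)
Conditions: Co2(CO)8 (1.05 equiv), toluene, rt; then 12, 65 °C, N2
Reagents that add atoms: octacarbonyldicobalt Co2(CO)8, O=C=[Co](=C=O)(=C=O)(=C=O)[Co](=C=O)(=C=O)(=C=O)=C=O
Why: Alkyne complexation by Co2(CO)8 followed by thermal ligand substitution places the short-bite diphosphine across the Co–Co bond, one phosphorus on each cobalt, as known for bis(phosphino)amines on alkyne–dicobalt complexes; the only stereocentre is that of the ligand.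

Step 6
Reactants: 14 Co2(CO)4(μ-12)(μ-10) complex (ligand enantiomer as required for (5R)-16); 6 1-methoxy-1-[4-(triisopropylsilyloxy)phenyl]propa-1,2-diene (2 equiv); 15 carbon monoxide
Product: 16 (5R)-2,5-dimethoxy-4-methylidene-3,5-bis[4-(triisopropylsilyloxy)phenyl]cyclopent-2-en-1-one
Conditions: CO (1 atm), toluene, 70 °C
Reagents that add atoms: none
Why: Proposed new method: loss of one CO from 14 frees a site on cobalt for the C5=C4 π-bond of 6, which inserts into the Co–C3 bond through its central carbon (C3–C4) and leaves cobalt on C5; under CO this tertiary alkyl should be carbonylated (C5–C1) before it can slip through an η3-allyl form to C6, and reductive elimination of the acyl onto C2 (C1–C2) releases 16. The closest known reaction type is the intermolecular cobalt-mediated Pauson–Khand reaction of alkyne–Co2(CO)6 complexes with allenes, which gives 4-alkylidenecyclopentenones but usually through the less substituted π-bond, together with the use of bridging bis(phosphino)amine ligands on such complexes for asymmetric induction with strained alkenes. Ring A closes in a metal-templated [2+2+1] manner: a five-membered cobaltacycle (Co, C2, C3, C4, C5) takes up CO and contracts to the carbocycle by C(acyl)–C(vinyl) reductive elimination. C5 becomes stereogenic when cobalt bonds to one enantiotopic face of C5=C4; ligand 12 makes the two cobalt atoms unequal, and at the reacting cobalt the C5 aryl group should turn away from the neighbouring PPh2 group, which, with 12 of the appropriate hand, is expected to give (5R). Three selectivities are needed: C2 next to C1 (secured by the methoxy group of the alkyne, which takes the position α to the carbonyl as in other alkoxyalkyne complexes); reaction at the internal allene π-bond with C5 bonded to CO (favoured by the methoxy and aryl donors on C5, which make this π-bond the better donor to the electron-poor cobalt, and by trapping under CO, but opposed by the steric preference for the CH2 terminus); and the C5 face (ligand control).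

Step 7
Reactants: 16 (5R)-2,5-dimethoxy-4-methylidene-3,5-bis[4-(triisopropylsilyloxy)phenyl]cyclopent-2-en-1-one
Product: 17 (4S,5R)-4-(bromomethyl)-4-hydroxy-2,5-dimethoxy-3,5-bis[4-(triisopropylsilyloxy)phenyl]cyclopent-2-en-1-one (OH cis to the C5 aryl)
Conditions: NBS (1.05 equiv), NaHCO3, acetone/H2O (5:1), 0 °C, dark
Reagents that add atoms: N-bromosuccinimide, O=C1CCC(=O)N1Br; water, O
Why: Halohydrin formation: Br+ should add to the exocyclic C4=C6 bond on the face anti to the bulky C5 aryl and water should open the bromonium ion at the more substituted, allylic C4 from the opposite face (anti addition), which sets C4 with OH cis to the C5 aryl, while the C1 carbonyl disfavours capture at C2.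

Step 8
Reactants: 17 (4S,5R)-4-(bromomethyl)-4-hydroxy-2,5-dimethoxy-3,5-bis[4-(triisopropylsilyloxy)phenyl]cyclopent-2-en-1-one
Product: 18 (3R,4R)-4,6-dimethoxy-4,7-bis[4-(triisopropylsilyloxy)phenyl]-1-oxaspiro[2.4]hept-6-en-5-one (4R,5R in the ring A numbering; oxirane oxygen cis to the C5 aryl)
Conditions: DBU, CH2Cl2, 0 °C to rt
Reagents that add atoms: none
Why: Intramolecular Williamson etherification (3-exo-tet displacement of the primary bromide by the C4 alkoxide) closes ring B without touching the C4–O bond, so the oxirane oxygen stays cis to the C5 aryl.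

Step 9
Reactants: 18 (3R,4R)-4,6-dimethoxy-4,7-bis[4-(triisopropylsilyloxy)phenyl]-1-oxaspiro[2.4]hept-6-en-5-one
Product: 19 (3R,4R)-4,7-bis(4-hydroxyphenyl)-4,6-dimethoxy-1-oxaspiro[2.4]hept-6-en-5-one (CNP0504072.1)
Conditions: TBAF, AcOH (1:1, 2.2 equiv), THF, 0 °C
Reagents that add atoms: none
Why: Fluoride-mediated cleavage of the two aryl silyl ethers, buffered with acetic acid to spare the allylic epoxide and the benzylic methyl ether, releases the phenols; no stereocentre is affected.

**Compound list**

1 | 4-iodophenol | Oc1ccc(I)cc1 | starting material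
2 | triisopropyl(4-iodophenoxy)silane | CC(C)[Si](Oc1ccc(I)cc1)(C(C)C)C(C)C | intermediate
3 | methoxyallene (1-methoxypropa-1,2-diene) | COC=C=C | starting material
4 | 1-lithio-1-methoxyallene | COC([Li])=C=C | intermediate
5 | (1-methoxyallenyl)zinc chloride | COC([Zn]Cl)=C=C | intermediate
6 | 1-methoxy-1-[4-(triisopropylsilyloxy)phenyl]propa-1,2-diene | COC(=C=C)c1ccc(O[Si](C(C)C)(C(C)C)C(C)C)cc1 | intermediate
7 | chloroacetaldehyde dimethyl acetal | COC(CCl)OC | starting material
8 | lithium methoxyacetylide | COC#C[Li] | intermediate
9 | (methoxyethynyl)zinc chloride | COC#C[Zn]Cl | intermediate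
10 | 1-(methoxyethynyl)-4-(triisopropylsilyloxy)benzene | COC#Cc1ccc(O[Si](C(C)C)(C(C)C)C(C)C)cc1 | intermediate
11 | 1-phenylethylamine (one enantiomer; configuration not encoded in the SMILES of 11, 12 and 14) | CC(N)c1ccccc1 | starting material
12 | N,N-bis(diphenylphosphino)-1-phenylethylamine | CC(N(P(c1ccccc1)c1ccccc1)P(c1ccccc1)c1ccccc1)c1ccccc1 | intermediate
13 | Co2(CO)6(μ-10), hexacarbonyl dicobalt complex with alkyne 10 bridging the Co–Co bond | COC12[Co]3(=C=O)(=C=O)(=C=O)[Co]1(=C=O)(=C=O)(=C=O)C23c1ccc(O[Si](C(C)C)(C(C)C)C(C)C)cc1 | intermediate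
14 | Co2(CO)4(μ-12)(μ-10), tetracarbonyl dicobalt complex with alkyne 10 bridging the Co–Co bond and diphosphine 12 bound through one phosphorus to each cobalt | COC12[Co-]34(=C=O)(=C=O)[P+](c5ccccc5)(c5ccccc5)N(C(C)c5ccccc5)[P+](c5ccccc5)(c5ccccc5)[Co-]14(=C=O)(=C=O)C23c1ccc(O[Si](C(C)C)(C(C)C)C(C)C)cc1 | intermediate
15 | carbon monoxide | [C-]#[O+] | starting material
16 | (5R)-2,5-dimethoxy-4-methylidene-3,5-bis[4-(triisopropylsilyloxy)phenyl]cyclopent-2-en-1-one | COC1=C(c2ccc(O[Si](C(C)C)(C(C)C)C(C)C)cc2)C(=C)[C@](OC)(c2ccc(O[Si](C(C)C)(C(C)C)C(C)C)cc2)C1=O | intermediate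
17 | (4S,5R)-4-(bromomethyl)-4-hydroxy-2,5-dimethoxy-3,5-bis[4-(triisopropylsilyloxy)phenyl]cyclopent-2-en-1-one | COC1=C(c2ccc(O[Si](C(C)C)(C(C)C)C(C)C)cc2)[C@@](O)(CBr)[C@](OC)(c2ccc(O[Si](C(C)C)(C(C)C)C(C)C)cc2)C1=O | intermediate
18 | (3R,4R)-4,6-dimethoxy-4,7-bis[4-(triisopropylsilyloxy)phenyl]-1-oxaspiro[2.4]hept-6-en-5-one | COC1=C(c2ccc(O[Si](C(C)C)(C(C)C)C(C)C)cc2)[C@@]2(CO2)[C@](OC)(c2ccc(O[Si](C(C)C)(C(C)C)C(C)C)cc2)C1=O | intermediate
19 | (3R,4R)-4,7-bis(4-hydroxyphenyl)-4,6-dimethoxy-1-oxaspiro[2.4]hept-6-en-5-one | COC1=C(c2ccc(O)cc2)[C@@]2(CO2)[C@](OC)(c2ccc(O)cc2)C1=O | target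

**Step count and risks**

Total: 9 steps. Longest linear sequence: 7 steps (1 → 2 → 10 → 14 → 16 → 17 → 18 → 19; steps 1, 3, 5, 6, 7, 8, 9).

Steps most likely to fail:

1. Step 6 (proposed new method). Insertion may run through the terminal π-bond of the allene with CO ending on C6, as the steric preference dictates. The phosphine-bridged complex may turn over too slowly at a temperature the allene tolerates. Facial discrimination by the remote stereocentre of the ligand may be weak. Low-valent cobalt may cleave the C5–OMe bond reductively. Fallback with known chemistry, setting out from alkyne 10 and coming back at 16: alkyne 10 is complexed with Co2(CO)8 and the Co2(CO)6 complex 13 is isolated and heated with propa-1,2-diene under CO (intermolecular allenic Pauson–Khand reaction in its usual 4-alkylidene mode; both π-bonds of the parent allene are equal) to give 2-methoxy-4-methylidene-3-[4-(triisopropylsilyloxy)phenyl]cyclopent-2-en-1-one F1. Palladium-catalysed α-arylation of the ketone at C5, its only enolisable position, with aryl iodide 2 (Pd2(dba)3, P(t-Bu)3, NaOtBu, toluene) gives racemic 2-methoxy-4-methylidene-3,5-bis[4-(triisopropylsilyloxy)phenyl]cyclopent-2-en-1-one F2. Its potassium enolate (KN(SiMe3)2, THF, −78 °C) is hydroxylated at C5 with the enantiomer of (camphorsulfonyl)oxaziridine that delivers oxygen to the face giving (5R)-5-hydroxy-2-methoxy-4-methylidene-3,5-bis[4-(triisopropylsilyloxy)phenyl]cyclopent-2-en-1-one F3. O-Methylation (MeI, Ag2O) then gives 16.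

2. Step 7. Water may be captured at C2 of the delocalised cation, followed by loss of methanol to an ene-dione. The bromonium ion may open to a free allylic cation, with loss of anti addition and of face control. The silyloxyarenes may be brominated. Fallback, setting out from 16 and coming back at 18: Shi epoxidation of the C4=C6 bond (carbohydrate-derived chiral ketone, Oxone (2KHSO5·KHSO4·K2SO4), K2CO3 buffer, MeCN/dimethoxymethane/H2O, 0 °C), with the ketone enantiomer chosen so that the dioxirane delivers oxygen to the face cis to the C5 aryl. Reagent control of a direct oxygen transfer replaces the anti-addition logic, and no cationic intermediate is formed.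

3. Step 3. The metallated methoxyacetylene may decompose before coupling, the zinc acetylide may homocouple, and the ynol ether may be hydrated to the arylacetate during isolation. Fallback, setting out from 2 and coming back at 10: iodine–magnesium exchange on 2 (i-PrMgCl·LiCl, THF) and acylation with N,2-dimethoxy-N-methylacetamide give 2-methoxy-1-[4-(triisopropylsilyloxy)phenyl]ethanone F4. Enolisation and triflation (KN(SiMe3)2, PhNTf2, THF, −78 °C) give (Z)-2-methoxy-1-[4-(triisopropylsilyloxy)phenyl]ethenyl trifluoromethanesulfonate F5. Base-induced elimination of triflate (KOtBu, THF, −78 to 0 °C) then gives ynol ether 10.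

**Further compounds**

F1 | step 6 | 2-methoxy-4-methylidene-3-[4-(triisopropylsilyloxy)phenyl]cyclopent-2-en-1-one | COC1=C(c2ccc(O[Si](C(C)C)(C(C)C)C(C)C)cc2)C(=C)CC1=O
F2 | step 6 | rac-2-methoxy-4-methylidene-3,5-bis[4-(triisopropylsilyloxy)phenyl]cyclopent-2-en-1-one | COC1=C(c2ccc(O[Si](C(C)C)(C(C)C)C(C)C)cc2)C(=C)C(c2ccc(O[Si](C(C)C)(C(C)C)C(C)C)cc2)C1=O
F3 | step 6 | (5R)-5-hydroxy-2-methoxy-4-methylidene-3,5-bis[4-(triisopropylsilyloxy)phenyl]cyclopent-2-en-1-one | COC1=C(c2ccc(O[Si](C(C)C)(C(C)C)C(C)C)cc2)C(=C)[C@](O)(c2ccc(O[Si](C(C)C)(C(C)C)C(C)C)cc2)C1=O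
F0 | step 7 | none | none
F4 | step 3 | 2-methoxy-1-[4-(triisopropylsilyloxy)phenyl]ethanone | COCC(=O)c1ccc(O[Si](C(C)C)(C(C)C)C(C)C)cc1
F5 | step 3 | (Z)-2-methoxy-1-[4-(triisopropylsilyloxy)phenyl]ethenyl trifluoromethanesulfonate | CO/C=C(/c1ccc(O[Si](C(C)C)(C(C)C)C(C)C)cc1)OS(=O)(=O)C(F)(F)F
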